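**Retrosynthetic overview**

- The target comes from fluoride desilylation of its bis(silyl) ether. Ring C (O11–C11a) is closed from a cis-isoflavan-4-ol as in pterocarpan biosynthesis, and C6a is set by transfer hydrogenation with dynamic kinetic resolution of a racemic 2'-hydroxyisoflavanone.
- The isoflavanone comes from a one-flask union of a chromanone enol silane (rings A and B) with a ring-D phenol carrying a (Z)-3-hydroxy-3-methylbutenyl chain on C7: oxidation to a p-quinone monoketal, closure of pyran ring E at the O–C8 bond, ionisation, then C6a–C6b bond formation.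
- Enabling feature: in ring D the pyran oxygen on C8 is para to O11 on C10a, and C6b is the only ring CH. Ring D is therefore a masked p-quinone monoketal (ketal carbon C8, carbonyl C10a), so the aryl C8–O bond can be made as an acetal bond and the same cation is electrophilic at C6b.
- Ring order: B (step 1), then E together with the C6a–C6b link (step 11), then C (step 12). Rings A and D are bought as 4-bromoresorcinol and 5-chlororesorcinol.
- Enol silane: acylation/cyclisation, Stille prenylation, enol silylation. Phenol: directed metalation–prenylation between two MOM ethers, Sonogashira coupling, monosilylation, Z-selective semihydrogenation.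

Key step: step 11

Remark: positions are given in pterocarpan numbering (ring A C1–C4a/C11b, ring B with O5/C6/C6a/C11a, ring C with O11, ring D C6b–C10a, ring E the dimethylpyran on C7–C8); the target is (6aR,11aR), cis-fused, and the (R,R)-catalyst of step 12 is assigned from the usual sense of induction with aryl ketones (4R carbinol).

**Route**

Step 1
Reactants: 1 4-bromobenzene-1,3-diol; 2 3-chloropropanoic acid
Product: 4 6-bromo-7-hydroxychroman-4-one, via chloropropiophenone 3 (not isolated)
Conditions: CF3SO3H, 80 °C; then 2 M NaOH (aq), 0 °C → rt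
Reagents that add atoms: none
Why: Friedel–Crafts acylation should go to the ring carbon ortho to one hydroxyl and para to the other (remote from bromine), and the ortho phenoxide then displaces chloride in an intramolecular Williamson etherification, the standard route from resorcinols to 7-hydroxychroman-4-ones.

Step 2
Reactants: 4 6-bromo-7-hydroxychroman-4-one
Product: 5 6-bromo-7-(triisopropylsilyloxy)chroman-4-one
Conditions: TIPSCl, imidazole, DMF, rt
Reagents that add atoms: chlorotriisopropylsilane, CC(C)[Si](Cl)(C(C)C)C(C)C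
Why: Silylation of the only hydroxyl; the bulky aryl silyl ether is chosen to survive the later coupling, oxidation, Lewis-acid and transfer-hydrogenation conditions and to leave with fluoride at the end.

Step 3
Reactants: 5 6-bromo-7-(triisopropylsilyloxy)chroman-4-one; 6 tributyl(3-methylbut-2-en-1-yl)stannane
Product: 7 6-(3-methylbut-2-en-1-yl)-7-(triisopropylsilyloxy)chroman-4-one
Conditions: Pd(PPh3)4 (5 mol %), DMF, 100 °C
Reagents that add atoms: none
Why: Stille coupling of the aryl bromide with the allylic stannane should deliver the linear prenyl arene under neutral, fluoride-free conditions that leave the ketone and silyl ether alone.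

Step 4
Reactants: 7 6-(3-methylbut-2-en-1-yl)-7-(triisopropylsilyloxy)chroman-4-one
Product: 8 tert-butyldimethyl{[6-(3-methylbut-2-en-1-yl)-7-(triisopropylsilyloxy)-2H-chromen-4-yl]oxy}silane
Conditions: TBSOTf, Et3N, CH2Cl2, 0 °C
Reagents that add atoms: tert-butyldimethylsilyl trifluoromethanesulfonate, CC(C)(C)[Si](C)(C)OS(=O)(=O)C(F)(F)F
Why: Soft enolisation and O-silylation of a ketone with a single enolisable position (C3 of the chromanone) gives one enol silane, used without chromatography.

Step 5
Reactants: 9 5-chlorobenzene-1,3-diol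
Product: 10 1-chloro-3,5-bis(methoxymethoxy)benzene
Conditions: MOMCl, i-Pr2NEt, CH2Cl2, 0 °C → rt
Reagents that add atoms: chloromethyl methyl ether, COCCl
Why: Double O-alkylation installs two metalation-directing acetal ethers.

Step 6
Reactants: 10 1-chloro-3,5-bis(methoxymethoxy)benzene; 11 1-bromo-3-methylbut-2-ene
Product: 12 5-chloro-1,3-bis(methoxymethoxy)-2-(3-methylbut-2-en-1-yl)benzene
Conditions: n-BuLi, THF, 0 °C; then CuBr·SMe2 (10 mol %), 11, −78 °C → rt
Reagents that add atoms: none
Why: Directed ortho-metalation removes the proton between the two MOM ethers (the chloride is not exchanged and the lithiated carbon is not next to chlorine, so no aryne forms), and copper-catalysed SN2 alkylation with prenyl bromide should give the linear prenyl arene.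

Step 7
Reactants: 12 5-chloro-1,3-bis(methoxymethoxy)-2-(3-methylbut-2-en-1-yl)benzene; 13 2-methylbut-3-yn-2-ol
Product: 14 4-[3,5-bis(methoxymethoxy)-4-(3-methylbut-2-en-1-yl)phenyl]-2-methylbut-3-yn-2-ol
Conditions: PdCl2(MeCN)2 (2 mol %), XPhos (6 mol %), Cs2CO3, MeCN, 80 °C
Reagents that add atoms: none
Why: Copper-free Sonogashira coupling; the electron-rich biarylphosphine allows oxidative addition into the unhindered aryl chloride and the free tertiary propargylic alcohol is tolerated.

Step 8
Reactants: 14 4-[3,5-bis(methoxymethoxy)-4-(3-methylbut-2-en-1-yl)phenyl]-2-methylbut-3-yn-2-ol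
Product: 15 5-(3-hydroxy-3-methylbut-1-yn-1-yl)-2-(3-methylbut-2-en-1-yl)benzene-1,3-diol
Conditions: HCl (2 M aq), MeOH, 40 °C
Reagents that add atoms: none
Why: Acid-catalysed methanolysis of the two MOM acetals under mild conditions that are expected to spare the prenyl group and the propargylic tertiary alcohol (a propargylic cation is hard to form).

Step 9
Reactants: 15 5-(3-hydroxy-3-methylbut-1-yn-1-yl)-2-(3-methylbut-2-en-1-yl)benzene-1,3-diol
Product: 16 5-(3-hydroxy-3-methylbut-1-yn-1-yl)-2-(3-methylbut-2-en-1-yl)-3-(triisopropylsilyloxy)phenol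
Conditions: TIPSCl (1.0 equiv), imidazole, DMF, 0 °C
Reagents that add atoms: chlorotriisopropylsilane, CC(C)[Si](Cl)(C(C)C)C(C)C
Why: The two phenolic hydroxyls are equivalent by symmetry, so monosilylation gives a single compound (bis-ether and diol are recycled), and the tertiary alcohol does not react with the bulky silyl chloride.

Step 10
Reactants: 16 5-(3-hydroxy-3-methylbut-1-yn-1-yl)-2-(3-methylbut-2-en-1-yl)-3-(triisopropylsilyloxy)phenol
Product: 17 5-[(1Z)-3-hydroxy-3-methylbut-1-en-1-yl]-2-(3-methylbut-2-en-1-yl)-3-(triisopropylsilyloxy)phenol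
Conditions: H2 (1 atm), Pd/CaCO3–Pb(OAc)2 (Lindlar catalyst), quinoline, EtOAc, rt
Reagents that add atoms: none
Why: Lindlar semihydrogenation adds hydrogen syn and stops at the alkene, setting the Z geometry that later holds the hydroxyl next to C8; the trisubstituted prenyl alkene is not reduced.

Step 11
Reactants: 17 5-[(1Z)-3-hydroxy-3-methylbut-1-en-1-yl]-2-(3-methylbut-2-en-1-yl)-3-(triisopropylsilyloxy)phenol; 8 tert-butyldimethyl{[6-(3-methylbut-2-en-1-yl)-7-(triisopropylsilyloxy)-2H-chromen-4-yl]oxy}silane
Product: 21 3-[6-hydroxy-2,2-dimethyl-7-(3-methylbut-2-en-1-yl)-8-(triisopropylsilyloxy)-2H-chromen-5-yl]-6-(3-methylbut-2-en-1-yl)-7-(triisopropylsilyloxy)chroman-4-one (racemic), via dimethyl monoketal 18 (not isolated), via pyran-fused mixed ketal 19 (not isolated), via oxocarbenium triflate 20 (not isolated)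
Conditions: PhI(OAc)2 (2.05 equiv), MeOH, −10 °C; evaporate (toluene); CSA (5 mol %), 4 Å MS, CH2Cl2, 0 °C; then 8 (1.5 equiv), TMSOTf (10 mol %), −78 → −40 °C
Reagents that add atoms: none
Why: PhI(OAc)2 in MeOH should oxidise the C10a phenol twice, with methanol entering para at C8, to the p-quinone monoketal 18 in which C8 is a ketal carbon; under CSA one methoxy group ionises and the tertiary hydroxyl, held over C8 by the Z-alkene, adds to the exocyclic methoxy-oxocarbenium (6-exo-trig), closing the 2H-pyran ring at the O–C8 bond as mixed ketal 19 (reversible, driven by methanol uptake on the sieves; direct capture by the hydroxyl during the oxidation leads to the same 19). TMSOTf then removes the second methoxy group to give the pyran-fused oxocarbenium ion 20, which is attacked by C3 of enol silane 8 at C6b, the carbon alpha to the C10a carbonyl and vinylogous to the oxocarbenium, and silyl transfer with tautomerisation restores aromatic ring D. Closest known reaction types: oxidation of para-unsubstituted phenols to p-quinone monoketals with hypervalent iodine in methanol, acetal exchange of quinone monoketals, and acid-promoted coupling of quinone monoketals with enol ethers, alkenes and arenes at the alpha carbon; here they are run in one flask without isolation. The only new stereocentre, C3 of the isoflavanone, is deliberately left racemic because it is alpha to the ketone and is equilibrated and set in step 12. Selectivity: attack at C8 and not at C6b in the oxidation rests on the para preference of phenol oxidation and on methanol as solvent; loss of the exocyclic methoxy group and not ring opening of 19 rests on the more accessible methoxy oxygen; C–C bond formation at C6b is secured because it is the only unsubstituted ring carbon, C10 carrying prenyl next to the deactivating C9 silyloxy group.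

Step 12
Reactants: 21 3-[6-hydroxy-2,2-dimethyl-7-(3-methylbut-2-en-1-yl)-8-(triisopropylsilyloxy)-2H-chromen-5-yl]-6-(3-methylbut-2-en-1-yl)-7-(triisopropylsilyloxy)chroman-4-one (racemic)
Product: 23 (6aR,11aR)-2,10-bis(3-methylbut-2-en-1-yl)-3,9-bis(triisopropylsilyloxy)pterocarpan carrying a 2,2-dimethyl-2H-pyran ring fused at C7–C8 (oxygen on C8), via cis-isoflavan-4-ol 22 (not isolated)
Conditions: [RuCl(p-cymene)((R,R)-TsDPEN)] (2 mol %), HCO2H–Et3N (5:2), EtOAc, 40 °C; then CF3CO2H, 0 °C
Reagents that add atoms: none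
Why: Noyori–Ikariya asymmetric transfer hydrogenation with dynamic kinetic resolution: C3 epimerises through the enol under Et3N while the catalyst delivers hydride anti to the aryl group to give the cis-(3R,4R)-alcohol 22, and acid then ionises the p-silyloxybenzylic C4–OH so that the C10a hydroxyl captures the cation in the biosynthesis-like closure of ring C, the cis ring fusion being the only unstrained one, so C6a stays R and C11a becomes R.

Step 13
Reactants: 23 (6aR,11aR)-2,10-bis(3-methylbut-2-en-1-yl)-3,9-bis(triisopropylsilyloxy)pterocarpan carrying a 2,2-dimethyl-2H-pyran ring fused at C7–C8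
Product: 24 Lespecyrtin E3
Conditions: Bu4NF, AcOH (1:1), THF, 0 °C
Reagents that add atoms: none
Why: Fluoride cleaves both aryl silyl ethers while acetic acid protonates the phenoxides, so the electron-rich product is not exposed to base; no stereocentre is touched.

**Compound list**

1 | 4-bromobenzene-1,3-diol | Oc1ccc(Br)c(O)c1 | starting material
2 | 3-chloropropanoic acid | OC(=O)CCCl | starting material
3 | 1-(5-bromo-2,4-dihydroxyphenyl)-3-chloropropan-1-one | O=C(CCCl)c1cc(Br)c(O)cc1O | intermediate (not isolated)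
4 | 6-bromo-7-hydroxychroman-4-one | O=C1CCOc2cc(O)c(Br)cc12 | intermediate
5 | 6-bromo-7-(triisopropylsilyloxy)chroman-4-one | O=C1CCOc2cc(O[Si](C(C)C)(C(C)C)C(C)C)c(Br)cc12 | intermediate
6 | tributyl(3-methylbut-2-en-1-yl)stannane | CCCC[Sn](CCCC)(CCCC)CC=C(C)C | starting material
7 | 6-(3-methylbut-2-en-1-yl)-7-(triisopropylsilyloxy)chroman-4-one | O=C1CCOc2cc(O[Si](C(C)C)(C(C)C)C(C)C)c(CC=C(C)C)cc12 | intermediate
8 | tert-butyldimethyl{[6-(3-methylbut-2-en-1-yl)-7-(triisopropylsilyloxy)-2H-chromen-4-yl]oxy}silane | CC(C)=CCc1cc2C(O[Si](C)(C)C(C)(C)C)=CCOc2cc1O[Si](C(C)C)(C(C)C)C(C)C | intermediate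
9 | 5-chlorobenzene-1,3-diol | Oc1cc(O)cc(Cl)c1 | starting material
10 | 1-chloro-3,5-bis(methoxymethoxy)benzene | COCOc1cc(Cl)cc(OCOC)c1 | intermediate
11 | 1-bromo-3-methylbut-2-ene | CC(C)=CCBr | starting material
12 | 5-chloro-1,3-bis(methoxymethoxy)-2-(3-methylbut-2-en-1-yl)benzene | COCOc1cc(Cl)cc(OCOC)c1CC=C(C)C | intermediate
13 | 2-methylbut-3-yn-2-ol | CC(C)(O)C#C | starting material
14 | 4-[3,5-bis(methoxymethoxy)-4-(3-methylbut-2-en-1-yl)phenyl]-2-methylbut-3-yn-2-ol | COCOc1cc(C#CC(C)(C)O)cc(OCOC)c1CC=C(C)C | intermediate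
15 | 5-(3-hydroxy-3-methylbut-1-yn-1-yl)-2-(3-methylbut-2-en-1-yl)benzene-1,3-diol | CC(C)=CCc1c(O)cc(C#CC(C)(C)O)cc1O | intermediate
16 | 5-(3-hydroxy-3-methylbut-1-yn-1-yl)-2-(3-methylbut-2-en-1-yl)-3-(triisopropylsilyloxy)phenol | CC(C)=CCc1c(O)cc(C#CC(C)(C)O)cc1O[Si](C(C)C)(C(C)C)C(C)C | intermediate
17 | 5-[(1Z)-3-hydroxy-3-methylbut-1-en-1-yl]-2-(3-methylbut-2-en-1-yl)-3-(triisopropylsilyloxy)phenol | CC(C)=CCc1c(O)cc(/C=C\C(C)(C)O)cc1O[Si](C(C)C)(C(C)C)C(C)C | intermediate
18 | 3-[(1Z)-3-hydroxy-3-methylbut-1-en-1-yl]-4,4-dimethoxy-6-(3-methylbut-2-en-1-yl)-5-(triisopropylsilyloxy)cyclohexa-2,5-dien-1-one | COC1(OC)C(/C=C\C(C)(C)O)=CC(=O)C(CC=C(C)C)=C1O[Si](C(C)C)(C(C)C)C(C)C | intermediate (not isolated)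
19 | 8a-methoxy-2,2-dimethyl-7-(3-methylbut-2-en-1-yl)-8-(triisopropylsilyloxy)-2H-chromen-6(8aH)-one (racemic) | COC12OC(C)(C)C=CC1=CC(=O)C(CC=C(C)C)=C2O[Si](C(C)C)(C(C)C)C(C)C | intermediate (not isolated)
20 | 2,2-dimethyl-7-(3-methylbut-2-en-1-yl)-6-oxo-8-(triisopropylsilyloxy)-2H,6H-chromen-1-ium trifluoromethanesulfonate | CC(C)=CCC1=C(O[Si](C(C)C)(C(C)C)C(C)C)C2=[O+]C(C)(C)C=CC2=CC1=O.[O-]S(=O)(=O)C(F)(F)F | intermediate (not isolated)
21 | 3-[6-hydroxy-2,2-dimethyl-7-(3-methylbut-2-en-1-yl)-8-(triisopropylsilyloxy)-2H-chromen-5-yl]-6-(3-methylbut-2-en-1-yl)-7-(triisopropylsilyloxy)chroman-4-one (racemic, C3 labile) | O=C1c2cc(CC=C(C)C)c(O[Si](C(C)C)(C(C)C)C(C)C)cc2OCC1c1c(O)c(CC=C(C)C)c(O[Si](C(C)C)(C(C)C)C(C)C)c2OC(C)(C)C=Cc12 | intermediate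
22 | (3R,4R)-3-[6-hydroxy-2,2-dimethyl-7-(3-methylbut-2-en-1-yl)-8-(triisopropylsilyloxy)-2H-chromen-5-yl]-6-(3-methylbut-2-en-1-yl)-7-(triisopropylsilyloxy)chroman-4-ol (cis) | CC(C)=CCc1cc2c(cc1O[Si](C(C)C)(C(C)C)C(C)C)OC[C@@H](c1c(O)c(CC=C(C)C)c(O[Si](C(C)C)(C(C)C)C(C)C)c3OC(C)(C)C=Cc13)[C@H]2O | intermediate (not isolated)
23 | (6aR,11aR)-2,10-bis(3-methylbut-2-en-1-yl)-3,9-bis(triisopropylsilyloxy)pterocarpan with a 2,2-dimethyl-2H-pyran ring fused at C7–C8 (oxygen on C8) | CC(C)=CCc1cc2c(cc1O[Si](C(C)C)(C(C)C)C(C)C)OC[C@H]1c3c4c(c(O[Si](C(C)C)(C(C)C)C(C)C)c(CC=C(C)C)c3O[C@@H]21)OC(C)(C)C=C4 | intermediate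
24 | Lespecyrtin E3 | CC(C)=CCc1cc2c(cc1O)OC[C@H]1c3c4c(c(O)c(CC=C(C)C)c3O[C@@H]21)OC(C)(C)C=C4 | target

**Step count and risks**

Total steps: 13. Longest linear sequence: 9 steps (steps 5–13); the enol silane branch (steps 1–4) joins at step 11.

Most likely to fail:

1. Step 11. During the oxidation the tertiary hydroxyl may add to C6b (ortho to the phenol oxygen) instead of C8, methanol may strip the silyl group from the dearomatised ring, or the enol silane may couple before the pyran ring has closed. Fallback, from 17 back to 21: the hydroxyl is taken out of the oxidation and the monoketal is isolated. Both hydroxyls of 17 are silylated with TESOTf/2,6-lutidine to the bis(triethylsilyl) ether F1. The aryl triethylsilyl group alone is removed with K2CO3 in MeOH at 0 °C to give the tertiary triethylsilyl ether phenol F2. Oxidation with PhI(OAc)2 in MeOH, where only external methanol can attack (para), gives the isolated dimethyl monoketal F3. F3 and 8 are then treated with catalytic TMSOTf in CH2Cl2 at −78 °C; silyl-ether transacetalisation closes the pyran at C8 and the resulting oxocarbenium ion couples with 8 to return to 21.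

2. Step 12. Hydride transfer to the hindered ketone may be slow, and the two interconverting enantiomers may be reduced with too small a rate difference, which would lower the enantiomeric purity after cyclisation. Fallback, from 21 back to 23: reduction with NaBH4 (MeOH–THF, 0 °C) gives the racemic isoflavan-4-ol mixture F4. Cyclisation with CF3CO2H as in step 12 gives the racemate made of 23 and its (6aS,11aS)-enantiomer F5. 23 is separated from F5 by preparative chromatography on a chiral stationary phase (amylose tris(3,5-dimethylphenylcarbamate)).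

3. Step 8. Acid may add a liberated phenol across the prenyl double bond (chroman formation) or solvolyse the propargylic alcohol. Fallback, from 9 back to 15, without acetal protecting groups: 9 is iodinated between the two hydroxyls (I2, NaHCO3, H2O, 0 °C) to 5-chloro-2-iodobenzene-1,3-diol F6. The iodide is coupled chemoselectively with stannane 6 (Pd(PPh3)4, DMF, 60 °C) to 5-chloro-2-(3-methylbut-2-en-1-yl)benzene-1,3-diol F7. The Sonogashira coupling of step 7 is run on F7 with 13 (additional Cs2CO3) to reach 15.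

**Further compounds**

F1 | step 11 | 5-[(1Z)-3-methyl-3-(triethylsilyloxy)but-1-en-1-yl]-2-(3-methylbut-2-en-1-yl)-1-(triethylsilyloxy)-3-(triisopropylsilyloxy)benzene | CC(C)=CCc1c(O[Si](CC)(CC)CC)cc(/C=C\C(C)(C)O[Si](CC)(CC)CC)cc1O[Si](C(C)C)(C(C)C)C(C)C
F2 | step 11 | 5-[(1Z)-3-methyl-3-(triethylsilyloxy)but-1-en-1-yl]-2-(3-methylbut-2-en-1-yl)-3-(triisopropylsilyloxy)phenol | CC(C)=CCc1c(O)cc(/C=C\C(C)(C)O[Si](CC)(CC)CC)cc1O[Si](C(C)C)(C(C)C)C(C)C
F3 | step 11 | 4,4-dimethoxy-3-[(1Z)-3-methyl-3-(triethylsilyloxy)but-1-en-1-yl]-6-(3-methylbut-2-en-1-yl)-5-(triisopropylsilyloxy)cyclohexa-2,5-dien-1-one | COC1(OC)C(/C=C\C(C)(C)O[Si](CC)(CC)CC)=CC(=O)C(CC=C(C)C)=C1O[Si](C(C)C)(C(C)C)C(C)C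
F4 | step 12 | 3-[6-hydroxy-2,2-dimethyl-7-(3-methylbut-2-en-1-yl)-8-(triisopropylsilyloxy)-2H-chromen-5-yl]-6-(3-methylbut-2-en-1-yl)-7-(triisopropylsilyloxy)chroman-4-ol (racemic, both diastereomers) | CC(C)=CCc1cc2c(cc1O[Si](C(C)C)(C(C)C)C(C)C)OCC(c1c(O)c(CC=C(C)C)c(O[Si](C(C)C)(C(C)C)C(C)C)c3OC(C)(C)C=Cc13)C2O
F5 | step 12 | (6aS,11aS)-enantiomer of 23 | CC(C)=CCc1cc2c(cc1O[Si](C(C)C)(C(C)C)C(C)C)OC[C@@H]1c3c4c(c(O[Si](C(C)C)(C(C)C)C(C)C)c(CC=C(C)C)c3O[C@H]21)OC(C)(C)C=C4
F6 | step 8 | 5-chloro-2-iodobenzene-1,3-diol | Oc1cc(Cl)cc(O)c1I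
F7 | step 8 | 5-chloro-2-(3-methylbut-2-en-1-yl)benzene-1,3-diol | CC(C)=CCc1c(O)cc(Cl)cc1O
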